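## Structural features

The target is a cross-conjugated cyclohexa-2,5-dienone (ring A: C1 carbonyl, C2 allyl, C3–H, C4, C5–OMe, C6–H) whose C4 is a fully substituted p-quinol methyl ether carbon. Besides its methoxy group, C4 carries a three-carbon chain: C8 (CH–CH3) is bonded to C4, and C7 (CH2) links C8 to a 3,4-dimethoxyphenyl ring (ring B). The only stereocentres, C4 (S) and C8 (S), are adjacent; one is quaternary and in the ring, the other tertiary and acyclic, and C8 is flanked only by a methyl and a methylene group, so there is no heteroatom handle for ordinary 1,2-induction. Fragile groups are the p-quinol ether at C4 (ionisation, dienone–phenol rearrangement or aromatisation under acid), the vinylogous ester C5(OMe)=C6–C1=O (hydrolysis, alkoxy exchange, confusion of O5 with O1), the terminal allyl group (migration into conjugation, hydrogenation) and the electron-rich ring B. The real difficulty is to make the congested C4–C8 bond while fixing both the C4/C8 relationship and the absolute configuration. The key step uses two latent features: C4–C5(OMe)–C6 is a disguised 2-methoxyallyl cation (C4 at the oxidation level of a quinone monoketal, C6 the nucleophilic end of the C5 enol ether), and C7 lies para to the 4-methoxy group of ring B and can carry a benzylic cation. C7 can therefore be tied to C6 while a rigid bicycle is needed and later released as CH2.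

## Logic of the disconnections

12 ⇒ 11. No bond of 12 is cut; in the retrosynthetic sense C7–H is exchanged for a C6–C7 bond and the C5 enol ether is written as a dimethyl ketal. The reason is that the acyclic C4/C8 pair becomes part of a rigid bicyclo[3.2.1]octene and the methyl group already sits on O5. The gain is stereochemical, not in size. The forward step must break C6–C7 heterolytically in preference to every other bond, reduce the C7 cation before oxygen or ring B traps it, and leave the C4 methoxy group in place.

11 ⇒ 10. The C5 ketal C–O bonds are cut back to the bridging ketone. O5 and O1 have to be distinguished while they still differ (strained saturated ketone against conjugated enone). After ring opening they would be the two ends of an unsymmetrical 1,3-dione, and methylation there would be expected to favour the less hindered O1. The gain is regiochemical certainty. The demand is chemoselective ketalisation without methanolysis of the non-enolisable β-diketone.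

10 ⇒ 5 + 9. C4–C8 and C6–C7 are cut. This removes the five-membered ring, two skeletal bonds and all four stereocentres, leaving two flat, achiral partners of similar size. The demands are bonding at C4 and not at C2, an aryl-endo approach, an alkene that keeps its Z geometry, and one face of the cation selected by a chiral counteranion.

5 ⇒ 4. One C4–OMe bond is cut, returning the ring to the aromatic level. The gain is an ordinary phenol. The demand is oxidation that delivers methanol para to the phenol oxygen and spares the allyl group.

4 ⇒ 3 ⇒ 1 + 2. The C2–allyl bond is cut (sigmatropic retron), then the O–allyl bond. The demand is migration to the ortho position that is para to a methoxy group and not to the one wedged between two oxygens.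

9 ⇒ 6 + 7 (through 8). The C7=C8 double bond is cut. The demand is kinetic Z selectivity, because the alkene geometry becomes the C8 configuration.

## Other disconnections considered

Alternative 1: The cut is at C3–C4 and C1–C2, so ring A is built by a [4+2] addition instead of being taken from an arene.
- **Forward key step.** The silyloxyfuran A1 (tert-butyl{[5-[(2S)-1-(3,4-dimethoxyphenyl)propan-2-yl]-4-methoxyfuran-2-yl]oxy}dimethylsilane) would add the dienal A2 (2-methylidenepent-4-enal) under a chiral oxazaborolidinium Lewis acid. Desilylation would collapse the bridged silyl ketal to the C1 ketone and C4 tertiary alcohol of A3 ((1S,5R)-1-allyl-5-hydroxy-4-methoxy-5-[(2S)-1-(3,4-dimethoxyphenyl)propan-2-yl]-2-oxocyclohex-3-ene-1-carbaldehyde).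
- **In favour.** C4 becomes quaternary as a diene terminus, not as a hindered electrophile. The donor pattern of A1 dictates the regiochemistry. The C5 methyl enol ether is carried unchanged from A1, so O5 and O1 are never confused; this equals what the ketal of the chosen plan achieves. Diels–Alder addition followed by oxa-bridge opening is established chemistry, which on precedent is better than step 5.
- **Against.** Lewis-acid-activated α-branched enals and silyloxyfurans tend towards open-chain Mukaiyama–Michael adducts. The catalyst's face selection is spent largely on C2, a centre destroyed later, while C4 depends on endo/exo control and induction from C8 beside a flat furan. A2 is volatile and polymerisable. A1 needs C8 from a separate asymmetric sequence. A3 still needs removal of the formyl group, introduction of C2=C3 and methylation of a hindered tertiary alcohol beside an enol ether.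
- **Comparison.** Both plans make C4 quaternary in a ring-forming step, but the chosen plan creates C4 and C8 together from two flat partners. A concerted cycloaddition is more predictable in regiochemistry than a cation cascade (a point for the alternative), but its relay to C4 is less direct. The chosen plan (seven steps) should be shorter by at least five.

Alternative 2: The cut is the O–C5 bond of a temporary tetrahydrofuran; the tether again runs through C7, but as a carbinol oxygen.
- **Forward key step.** In the prochiral dienone A4 (4-[(1R,2S)-1-(3,4-dimethoxyphenyl)-1-hydroxypropan-2-yl]-4-methoxycyclohexa-2,5-dien-1-one) the C7 hydroxyl would add reversibly, 5-exo-trig, to the β-carbon of one enone arm. This would give the cis-fused A5 ((2R,3S,3aR,7aS)-2-(3,4-dimethoxyphenyl)-3a-methoxy-3-methyl-3,3a,7,7a-tetrahydrobenzofuran-6(2H)-one) and decide C4 and C5.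
- **In favour.** The closure is an equilibrium, so C4 is set under thermodynamic control by the existing C7/C8 centres. Desymmetrising hetero-Michael additions to 4,4-disubstituted cyclohexadienones are well known, so this key step is better precedented than step 5. A4 would come from the same kind of hypervalent-iodine oxidation in methanol that gives 5, which is equal in simplicity.
- **Against.** A4 carries neither the allyl group nor the C5 methoxy group. After A5 an α-allylation at C2, a dehydrogenation across C5–C6, a reductive cleavage of the benzylic C7–O bond and an O-methylation would be needed, the last with the O5/O1 site problem the chosen route avoids. The adduct can revert by β-elimination whenever C6 is enolised. The C7 stereocentre must be built enantioselectively only to be removed.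
- **Comparison.** Both plans use a sacrificial link from C7 to the ring (C7–O–C5 here, C7–C6 there), but only the chosen plan forms C4–C8 in the same step. The reversible oxa-Michael closure is the safer elementary step (a point for the alternative); the cation cascade is the more productive one. The alternative is clearly longer (an estimated twelve steps or more against seven).

Alternative 3: The cut is the C4–C5 bond.
- **Forward key step.** A chiral triazolylidene carbene would turn the aldehyde of the acyclic keto-aldehyde A6 (2-{2-[(4S)-5-(3,4-dimethoxyphenyl)-4-methyl-3-oxopentyl]-1,3-dioxolan-2-yl}acetaldehyde) into an acyl anion equivalent. This would add to the C4 ketone (intramolecular crossed benzoin reaction) and close the ring as the α-ketol A7 ((8R)-8-hydroxy-8-[(2S)-1-(3,4-dimethoxyphenyl)propan-2-yl]-1,4-dioxaspiro[4.5]decan-7-one).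
- **In favour.** Aldehyde–ketone benzoin closures to tertiary α-ketols under chiral triazolium catalysis are known, so on precedent this key step is better than step 5. The C4 oxygen and C5 carbonyl arrive together under catalyst control. With C1 still a ketal, the C5 ketone could be converted into its methyl enol ether without interference from O1, which equals the regiochemical certainty of the chosen ketal route.
- **Against.** C8 of A6 is an enolisable centre α to the accepting ketone, so the basic carbene conditions threaten its configuration. An α-branched ketone is a poor benzoin acceptor and aldol pathways compete. A7 is a saturated ring at too low an oxidation level: tertiary-alcohol methylation, enol-ether formation, ketal removal, allylation at C2 against the more acidic C6 and introduction of C2=C3 would remain.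
- **Comparison.** The alternative builds ring A from a chain and sets only C4 in its key step; the chosen plan keeps the ring of an inexpensive phenol and sets C4 and C8 at once. The carbene closure is better understood than the ion-pair cycloaddition (a point for the alternative) but puts C8 at risk. The chosen plan is shorter by a wide margin.

Key step: step 5

Remarks on the chemistry (assumptions):
- Which hand of the chiral acid gives 10 and not its mirror image cannot be predicted. It is assumed to be settled by screening both hands and by an independent assignment of 10.
- Configuration check: the 6-endo-methyl, 7-endo-aryl adduct 10, (1S,5S,6S,7R), maps onto (4S,8S) of 12. The skeleton of precursor 5 needs no change.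
- In the cation from 5 the positive charge sits on C4 and, through C3, on C2. C6 is the nucleophilic α-carbon of the C5 enol ether, which is why it closes the ring second.
- The methyl group is put back on O5 as a bridging ketal (step 6) before C6–C7 is broken. A late O-methylation of the ring-opened 1,3-dione would be expected to favour O1.

Step 1
Reactants: 1 3,4-dimethoxyphenol; 2 allyl bromide
Product: 3 4-(allyloxy)-1,2-dimethoxybenzene
Conditions: K2CO3, acetone, reflux
Reagents that add atoms: none
Why: Williamson ether synthesis; the phenoxide is alkylated at oxygen by the primary allylic bromide under mild carbonate conditions, and no stereocentre is involved.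

Step 2
Reactants: 3 4-(allyloxy)-1,2-dimethoxybenzene
Product: 4 2-allyl-4,5-dimethoxyphenol
Conditions: PhNEt2, 190 °C, sealed tube
Reagents that add atoms: none
Why: Aromatic Claisen rearrangement ([3,3] shift, then tautomerisation); the ortho position para to the 3-methoxy group is open whereas the other is wedged between two oxygen substituents, so the allyl group should arrive mainly at the carbon that becomes C2.

Step 3
Reactants: 4 2-allyl-4,5-dimethoxyphenol
Product: 5 2-allyl-4,4,5-trimethoxycyclohexa-2,5-dien-1-one
Conditions: PhI(OAc)2, MeOH, 0 °C; NaHCO3
Reagents that add atoms: methanol, CO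
Why: Oxidative dearomatisation of a p-methoxyphenol by a trivalent iodine reagent; methanol adds para to the phenol oxygen at the carbon that already bears OMe, giving the achiral quinone monoketal, with the allyl and 5-methoxy groups as spectators.

Step 4
Reactants: 6 3,4-dimethoxybenzaldehyde (veratraldehyde); 7 ethyltriphenylphosphonium bromide
Product: 9 (Z)-1,2-dimethoxy-4-(prop-1-en-1-yl)benzene, via ethylidenetriphenylphosphorane 8 (not isolated)
Conditions: 7, NaN(SiMe3)2, THF, 0 °C; then 6, −78 °C to rt; AgNO3-silica
Reagents that add atoms: none
Why: Wittig reaction of a non-stabilised ylide under lithium-free conditions; kinetic formation of the cis-oxaphosphetane should give mainly the Z alkene, and residual E isomer is removed on silver nitrate-impregnated silica because it would lead to the C8 epimer.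

Step 5
Reactants: 5 2-allyl-4,4,5-trimethoxycyclohexa-2,5-dien-1-one; 9 (Z)-1,2-dimethoxy-4-(prop-1-en-1-yl)benzene
Product: 10 (1S,5S,6S,7R)-3-allyl-7-(3,4-dimethoxyphenyl)-5-methoxy-6-methylbicyclo[3.2.1]oct-3-ene-2,8-dione (7-endo-aryl, 6-endo-methyl)
Conditions: 9 (1.5 equiv), chiral imidodiphosphorimidate acid HN[P(=NSO2CF3)(3,3'-Ar2-1,1'-binaphthalene-2,2'-diolate)]2, Ar = 3,5-(CF3)2C6H3 (5 mol%), CH2Cl2, −60 °C; Et3N at −60 °C
Reagents that add atoms: none
Why: Proposed new method: the confined, strongly acidic catalyst ionises one C4 methoxy group of 5 and holds the flat 4-methoxy cation as a contact ion pair; the electron-rich terminus C8 of 9 bonds to C4, the resulting veratryl-type cation at C7 is captured by C6 (5-endo cation–enol ether closure of the ring C4–C8–C7–C6–C5, the second bond of a formal (3+2) addition of a 2-methoxyallyl cation and the [5+2] mode across C4/C6), and the bridging C5 oxocarbenium passes its methyl group to the liberated methanol (dimethyl ether), which returns the proton. The closest known reaction types are the achiral acid-promoted cycloaddition of p-quinone monoketal cations with propenylarenes to bicyclo[3.2.1]octenediones and counteranion-directed additions of oxocarbenium ions to alkenes under imidodiphosphorimidate catalysis. C4 is set in the absolute sense by the face of the cation that the chiral anion leaves open; C8 is set relative to C4 by the Z geometry of 9 together with the stacked aryl-endo approach (methyl syn to C3); C7 (aryl endo) and C6 follow from closure on the same face and are erased later, so leakage at C7 is harmless. The step needs bonding at C4 and not at C2 or C6: C2 is encumbered by the allyl group and would have to become an all-carbon quaternary centre, C6 is deactivated as an electrophile by the 5-methoxy group, C4 carries the highest positive charge, and low temperature with a non-nucleophilic anion favours this compact 1,2-mode. Closure at C6 rather than at O5 is expected from the carbon-centred nucleophilicity of the vinylogous ester, and the Z geometry of 9 is protected by the low temperature and the absence of free strong acid.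

Step 6
Reactants: 10 (1S,5S,6S,7R)-3-allyl-7-(3,4-dimethoxyphenyl)-5-methoxy-6-methylbicyclo[3.2.1]oct-3-ene-2,8-dione
Product: 11 (1S,5S,6S,7R)-3-allyl-7-(3,4-dimethoxyphenyl)-5,8,8-trimethoxy-6-methylbicyclo[3.2.1]oct-3-en-2-one
Conditions: HC(OMe)3, MeOH, camphorsulfonic acid (cat.), 0 °C to rt; Et3N
Reagents that add atoms: trimethyl orthoformate, COC(OC)OC; methanol, CO
Why: Acid-catalysed ketalisation with an orthoester as dehydrating agent; the bridging ketone (C5 of the target) is strained, non-conjugated and flanked by electron-withdrawing groups, hence more electrophilic than the conjugated enone carbonyl, and no stereocentre is created or disturbed.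

Step 7
Reactants: 11 (1S,5S,6S,7R)-3-allyl-7-(3,4-dimethoxyphenyl)-5,8,8-trimethoxy-6-methylbicyclo[3.2.1]oct-3-en-2-one
Product: 12 (4S)-2-allyl-4-[(2S)-1-(3,4-dimethoxyphenyl)propan-2-yl]-4,5-dimethoxycyclohexa-2,5-dien-1-one
Conditions: Et3SiH, Me3SiOTf (cat.), CH2Cl2 (0.02 M), −78 to −40 °C; Et3N
Reagents that add atoms: none
Why: Proposed new method: the Lewis acid ionises the strained bridging ketal to the C5 methoxy-oxocarbenium ion, whose empty orbital overlaps the C6–C7 bond (the microscopic reverse of the ring closure of step 5); Grob-type (retro-Prins) heterolysis of this bond, the only one that releases a stabilised cation, gives the veratryl-type C7 cation and leaves the methyl group on O5 as the C5(OMe)=C6–C1=O vinylogous ester, and Et3SiH reduces the cation to C7H2 (ionic hydrogenation); the closest known reaction types are the acid-induced C6–C7 ionisation (bridge migration) of such bicyclooctenediones through the benzylic cation and the Et3SiH/silyl triflate reduction of ketals and benzylic cations. C4 and C8 are untouched, C6 and C7 cease to be stereocentres, and high dilution favours the unimolecular fragmentation over bimolecular hydride attack at C5.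

## Compound list

1 | 3,4-dimethoxyphenol | COc1ccc(O)cc1OC | starting material
2 | allyl bromide | C=CCBr | starting material
3 | 4-(allyloxy)-1,2-dimethoxybenzene | C=CCOc1ccc(OC)c(OC)c1 | intermediate
4 | 2-allyl-4,5-dimethoxyphenol | C=CCc1cc(OC)c(OC)cc1O | intermediate
5 | 2-allyl-4,4,5-trimethoxycyclohexa-2,5-dien-1-one | C=CCC1=CC(OC)(OC)C(OC)=CC1=O | intermediate
6 | 3,4-dimethoxybenzaldehyde (veratraldehyde) | COc1ccc(C=O)cc1OC | starting material
7 | ethyltriphenylphosphonium bromide | CC[P+](c1ccccc1)(c1ccccc1)c1ccccc1.[Br-] | starting material
8 | ethylidenetriphenylphosphorane | CC=P(c1ccccc1)(c1ccccc1)c1ccccc1 | intermediate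
9 | (Z)-1,2-dimethoxy-4-(prop-1-en-1-yl)benzene | C/C=C\c1ccc(OC)c(OC)c1 | intermediate
10 | (1S,5S,6S,7R)-3-allyl-7-(3,4-dimethoxyphenyl)-5-methoxy-6-methylbicyclo[3.2.1]oct-3-ene-2,8-dione | C=CCC1=C[C@@]2(OC)[C@@H](C)[C@@H](c3ccc(OC)c(OC)c3)[C@H](C2=O)C1=O | intermediate
11 | (1S,5S,6S,7R)-3-allyl-7-(3,4-dimethoxyphenyl)-5,8,8-trimethoxy-6-methylbicyclo[3.2.1]oct-3-en-2-one | C=CCC1=C[C@@]2(OC)[C@@H](C)[C@@H](c3ccc(OC)c(OC)c3)[C@H](C2(OC)OC)C1=O | intermediate
12 | (4S)-2-allyl-4-[(2S)-1-(3,4-dimethoxyphenyl)propan-2-yl]-4,5-dimethoxycyclohexa-2,5-dien-1-one | C=CCC1=C[C@@](OC)([C@@H](C)Cc2ccc(OC)c(OC)c2)C(OC)=CC1=O | target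

## Step count and least certain steps

Total step count: 7. Longest linear sequence: 6 (steps 1, 2, 3, 5, 6, 7); step 4 is a one-step branch.

**Step 5 (key step).**
- *Most likely failure:* the first bond forms at C2, the carbon α to the carbonyl that acid-promoted additions of propenylarenes to cations of this kind normally choose, so that closure at C6 builds the isomeric bridgehead-allyl skeleton. Next in likelihood are loss of alkene geometry through reversible addition (C8 epimer series) and too small a difference between the two faces of the ion pair. If the C5 oxocarbenium is caught by methanol instead of losing its methyl group, that material is 11 and enters step 7 directly.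
- *Fallback (known reactions, no cation chemistry at C4):* it sets out from 9 and returns at 12.
 - Copper-catalysed enantioselective protoboration of 9 (B2pin2, MeOH, CuCl, NaOtBu, chiral bisphosphine) should place boron on the methyl-bearing carbon and give (S)-2-[1-(3,4-dimethoxyphenyl)propan-2-yl]-4,4,5,5-tetramethyl-1,3,2-dioxaborolane F1.
 - Stereoretentive coupling of F1 with the dilithio derivative of 4-bromo-3-methoxyphenol (boronate complex, 1,2-metallate shift triggered by Ph3BiF2) should give 3-methoxy-4-[(2S)-1-(3,4-dimethoxyphenyl)propan-2-yl]phenol F2.
 - O-Allylation with 2 (K2CO3) gives 4-(allyloxy)-1-[(2S)-1-(3,4-dimethoxyphenyl)propan-2-yl]-2-methoxybenzene F3, and Claisen rearrangement gives 2-allyl-5-methoxy-4-[(2S)-1-(3,4-dimethoxyphenyl)propan-2-yl]phenol F4.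
 - PhI(OAc)2 in methanol then adds methanol para to the phenol oxygen to give 12 together with its C4 epimer (4R)-2-allyl-4-[(2S)-1-(3,4-dimethoxyphenyl)propan-2-yl]-4,5-dimethoxycyclohexa-2,5-dien-1-one F5, to be separated by chromatography. The price is the lack of control at C4.

**Step 7.**
- *Most likely failure:* hydride transfer to the C5 oxocarbenium before fragmentation (bridging methyl ether, a dead end), capture of the C7 cation by the enol-ether oxygen or ring B, or ionisation of the C4 methoxy group of 12 if the mixture warms.
- *Fallback (known reactions):* it sets out from 10 and returns at 12.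
 - Acid-induced bridge migration of 10 (CF3CO2H, CH2Cl2) gives (2R,3S,3aR)-5-allyl-2-(3,4-dimethoxyphenyl)-3a-methoxy-3-methyl-3,3a-dihydrobenzofuran-6(2H)-one F6 (either C2 epimer serves).
 - Ionic hydrogenolysis of its benzylic C–O bond (Et3SiH, BF3·OEt2) gives the vinylogous acid (4S)-2-allyl-5-hydroxy-4-methoxy-4-[(2S)-1-(3,4-dimethoxyphenyl)propan-2-yl]cyclohexa-2,5-dien-1-one F7.
 - O-Methylation (Me3SiCHN2, MeOH) gives 12 together with the O1-methylated isomer (6S)-4-allyl-3,6-dimethoxy-6-[(2S)-1-(3,4-dimethoxyphenyl)propan-2-yl]cyclohexa-2,4-dien-1-one F8. The two are separated and F8 is hydrolysed back to F7 (aq. HCl, THF) for recycling. The weakness is the uncontrolled site of methylation.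

**Step 6.**
- *Most likely failure:* methanol adds to the strained C5 carbonyl and cleaves the C5–C6 bond (retro-Claisen opening of the non-enolisable β-diketone), or the acid triggers premature C6–C7 ionisation.
- *Fallback:* it sets out from 10 and returns at 12 with no isolated ketal. MeOSiMe3 and Me3SiOTf in CH2Cl2 at −78 °C, with Et3SiH already present, generate the C5 methoxy-oxocarbenium under aprotic conditions so that it fragments and is reduced in the same flask. No new compound is made (F0).

**Step 4.**
- *Most likely failure:* incomplete Z selectivity (aromatic aldehydes are less Z-selective than aliphatic ones), inefficient removal of the E isomer, or Z-to-E drift on storage; each feeds the C8 epimer series.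
- *Fallback:* it sets out from 6 and returns at 9. Corey–Fuchs olefination (CBr4, PPh3) gives 4-(2,2-dibromovinyl)-1,2-dimethoxybenzene F9; n-BuLi then MeI gives 1,2-dimethoxy-4-(prop-1-yn-1-yl)benzene F10; semi-hydrogenation (H2, Pd/CaCO3 poisoned with Pb(OAc)2, quinoline) gives 9 with the geometry fixed by syn addition of hydrogen.

## Further compounds

F1 | step 5 | (S)-2-[1-(3,4-dimethoxyphenyl)propan-2-yl]-4,4,5,5-tetramethyl-1,3,2-dioxaborolane | CC1(C)OB(OC1(C)C)[C@@H](C)Cc1ccc(OC)c(OC)c1
F2 | step 5 | 3-methoxy-4-[(2S)-1-(3,4-dimethoxyphenyl)propan-2-yl]phenol | COc1cc(O)ccc1[C@@H](C)Cc1ccc(OC)c(OC)c1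
F3 | step 5 | 4-(allyloxy)-1-[(2S)-1-(3,4-dimethoxyphenyl)propan-2-yl]-2-methoxybenzene | C=CCOc1ccc([C@@H](C)Cc2ccc(OC)c(OC)c2)c(OC)c1
F4 | step 5 | 2-allyl-5-methoxy-4-[(2S)-1-(3,4-dimethoxyphenyl)propan-2-yl]phenol | C=CCc1cc([C@@H](C)Cc2ccc(OC)c(OC)c2)c(OC)cc1O
F5 | step 5 | (4R)-2-allyl-4-[(2S)-1-(3,4-dimethoxyphenyl)propan-2-yl]-4,5-dimethoxycyclohexa-2,5-dien-1-one | C=CCC1=C[C@](OC)([C@@H](C)Cc2ccc(OC)c(OC)c2)C(OC)=CC1=O
F6 | step 7 | (2R,3S,3aR)-5-allyl-2-(3,4-dimethoxyphenyl)-3a-methoxy-3-methyl-3,3a-dihydrobenzofuran-6(2H)-one | C=CCC1=C[C@@]2(OC)[C@@H](C)[C@H](c3ccc(OC)c(OC)c3)OC2=CC1=O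
F7 | step 7 | (4S)-2-allyl-5-hydroxy-4-methoxy-4-[(2S)-1-(3,4-dimethoxyphenyl)propan-2-yl]cyclohexa-2,5-dien-1-one | C=CCC1=C[C@@](OC)([C@@H](C)Cc2ccc(OC)c(OC)c2)C(O)=CC1=O
F8 | step 7 | (6S)-4-allyl-3,6-dimethoxy-6-[(2S)-1-(3,4-dimethoxyphenyl)propan-2-yl]cyclohexa-2,4-dien-1-one | C=CCC1=C[C@@](OC)([C@@H](C)Cc2ccc(OC)c(OC)c2)C(=O)C=C1OC
F0 | step 6 | none | none
F9 | step 4 | 4-(2,2-dibromovinyl)-1,2-dimethoxybenzene | COc1ccc(C=C(Br)Br)cc1OC
F10 | step 4 | 1,2-dimethoxy-4-(prop-1-yn-1-yl)benzene | CC#Cc1ccc(OC)c(OC)c1
A1 | alternative 1 | tert-butyl{[5-[(2S)-1-(3,4-dimethoxyphenyl)propan-2-yl]-4-methoxyfuran-2-yl]oxy}dimethylsilane | COc1cc(O[Si](C)(C)C(C)(C)C)oc1[C@@H](C)Cc1ccc(OC)c(OC)c1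
A2 | alternative 1 | 2-methylidenepent-4-enal | C=CCC(=C)C=O
A3 | alternative 1 | (1S,5R)-1-allyl-5-hydroxy-4-methoxy-5-[(2S)-1-(3,4-dimethoxyphenyl)propan-2-yl]-2-oxocyclohex-3-ene-1-carbaldehyde | C=CC[C@@]1(C=O)C[C@@](O)([C@@H](C)Cc2ccc(OC)c(OC)c2)C(OC)=CC1=O
A4 | alternative 2 | 4-[(1R,2S)-1-(3,4-dimethoxyphenyl)-1-hydroxypropan-2-yl]-4-methoxycyclohexa-2,5-dien-1-one | COC1(C=CC(=O)C=C1)[C@@H](C)[C@@H](O)c1ccc(OC)c(OC)c1
A5 | alternative 2 | (2R,3S,3aR,7aS)-2-(3,4-dimethoxyphenyl)-3a-methoxy-3-methyl-3,3a,7,7a-tetrahydrobenzofuran-6(2H)-one | O=C1C=C[C@@]2(OC)[C@@H](C)[C@H](c3ccc(OC)c(OC)c3)O[C@H]2C1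
A6 | alternative 3 | 2-{2-[(4S)-5-(3,4-dimethoxyphenyl)-4-methyl-3-oxopentyl]-1,3-dioxolan-2-yl}acetaldehyde | O=CCC1(CCC(=O)[C@@H](C)Cc2ccc(OC)c(OC)c2)OCCO1
A7 | alternative 3 | (8R)-8-hydroxy-8-[(2S)-1-(3,4-dimethoxyphenyl)propan-2-yl]-1,4-dioxaspiro[4.5]decan-7-one | C1C[C@@](O)([C@@H](C)Cc2ccc(OC)c(OC)c2)C(=O)CC13OCCO3
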